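**Retrosynthetic overview**
- The CH2 bridge between C7 of the benzofuran (ring A) and C3 of the pyranone (ring C) is cut last. It is made from a phenolic Mannich base, which reacts as its ortho-quinone methide, and the free 4-hydroxypyranone.
- Ring B (dihydrofuran) is cut at C3–C2. The open form is an achiral aryl 2-alkylallyl ether with a carbene precursor (a sulfonylhydrazone) on the carbon that becomes C3. An enantioselective cobalt-catalysed radical 1,5-C–H alkylation closes ring B, sets C2 and leaves both alkenes in place.
- Enabling feature: C2 carries O1 and the exocyclic C(=CH2) carbon and lies 1,5 to C3 along C3–C3a–C7a–O1–C2. In the open ether its CH2 therefore holds the weakest and the only reachable C–H bonds. O1 is para to the acetyl group of ring A, so the C2v symmetry of phloroacetophenone makes the O-alkylation site unique and the two ring CH positions (later C3a and C7) equivalent.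
- The hydrazone comes from phloroacetophenone by Mitsunobu etherification with a C9 dienol (methallyl alcohol dianion plus prenyl bromide), Vilsmeier–Haack formylation, pivaloylation and condensation. The pyranone comes from methyl 3-oxopentanoate by γ-acylation and lactonisation.
- Ring order: ring A is bought, ring B is closed in step 6, and ring C is closed separately in step 9 and joined in step 11.

Key step: step 6

Assumption: the sense of induction of the cobalt amidoporphyrin at an oxygen-tethered allylic CH2 is taken from its nitrogen-tethered analogues. Both ligand antipodes are accessible, and the one that delivers (2R) is used.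

**Step 1**
Reactants: 1 2-methylprop-2-en-1-ol (methallyl alcohol); 2 1-bromo-3-methylbut-2-ene (prenyl bromide)
Product: 4 6-methyl-2-methylidenehept-5-en-1-ol, via dilithiated methallyl alcohol 3 (not isolated)
Conditions: n-BuLi (2.2 equiv), TMEDA, Et2O, 0 °C to rt; then 2, THF, −78 °C to rt; H2O
Reagents that add atoms: none
Why: Double deprotonation gives the O,C-dianion, whose allylic carbanion end is alkylated at the primary carbon of the allylic bromide (dianion alkylation, SN2); no stereocentre is formed.

**Step 2**
Reactants: 4 6-methyl-2-methylidenehept-5-en-1-ol; 5 1-(2,4,6-trihydroxyphenyl)ethan-1-one (phloroacetophenone, dried azeotropically)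
Product: 6 1-{2,6-dihydroxy-4-[(6-methyl-2-methylidenehept-5-en-1-yl)oxy]phenyl}ethan-1-one
Conditions: PPh3, DIAD, THF, 0 °C to rt (5 in slight excess)
Reagents that add atoms: none
Why: Mitsunobu etherification picks the 4-OH, the most acidic hydroxyl and the only one not chelated to the acetyl group; C-alkylation is avoided, and both ends of the 2-substituted allyl unit are CH2, so SN2 and SN2′ give the same ether.

**Step 3**
Reactants: 6 1-{2,6-dihydroxy-4-[(6-methyl-2-methylidenehept-5-en-1-yl)oxy]phenyl}ethan-1-one
Product: 8 3-acetyl-2,4-dihydroxy-6-[(6-methyl-2-methylidenehept-5-en-1-yl)oxy]benzaldehyde, via aryl iminium chloride 7 (not isolated)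
Conditions: [Me2N=CHCl]Cl (1.1 equiv), MeCN/DMF, 0 °C to rt; then aq NaOAc, rt
Reagents that add atoms: (chloromethylidene)dimethyliminium chloride, C[N+](C)=CCl.[Cl-]; water, O
Why: Vilsmeier–Haack formylation of a ring activated by three oxygens; the two free positions are equivalent by symmetry, the first formyl group deactivates the ring against a second attack, and the low temperature keeps the acetyl methyl group and the alkenes untouched.

**Step 4**
Reactants: 8 3-acetyl-2,4-dihydroxy-6-[(6-methyl-2-methylidenehept-5-en-1-yl)oxy]benzaldehyde
Product: 9 2-acetyl-4-formyl-5-[(6-methyl-2-methylidenehept-5-en-1-yl)oxy]benzene-1,3-diyl bis(2,2-dimethylpropanoate)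
Conditions: PivCl (2.5 equiv), Et3N, DMAP (cat.), CH2Cl2, 0 °C to rt
Reagents that add atoms: pivaloyl chloride, CC(C)(C)C(=O)Cl
Why: DMAP-catalysed O-acylation caps both phenols; pivalate offers no C–H bond within reach of the later carbene centre, is too hindered for acyl shift to the hydrazone nitrogen or to the acetyl enolate (Baker–Venkataraman type) under carbonate, and leaves by mild methanolysis.

**Step 5**
Reactants: 9 2-acetyl-4-formyl-5-[(6-methyl-2-methylidenehept-5-en-1-yl)oxy]benzene-1,3-diyl bis(2,2-dimethylpropanoate)
Product: 10 (E)-2,4,6-triisopropylbenzenesulfonylhydrazone of aldehyde 9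
Conditions: 2,4,6-iPr3C6H2SO2NHNH2 (1.05 equiv), THF, rt
Reagents that add atoms: 2,4,6-triisopropylbenzenesulfonohydrazide, CC(C)c1cc(C(C)C)c(S(=O)(=O)NN)c(C(C)C)c1
Why: Sulfonylhydrazone condensation occurs at the aldehyde only, because the doubly ortho-substituted methyl ketone is far less electrophilic; the hindered sulfonyl group allows diazo release at low temperature in the next step.

**Step 6**
Reactants: 10 (E)-2,4,6-triisopropylbenzenesulfonylhydrazone of aldehyde 9
Product: 12 (2R)-5-acetyl-2-(6-methylhepta-1,5-dien-2-yl)-2,3-dihydro-1-benzofuran-4,6-diyl bis(2,2-dimethylpropanoate), via aryldiazomethane 11 (not isolated)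
Conditions: [Co(3,5-DitBu-ChenPhyrin)] (5 mol %), Cs2CO3 (1.2 equiv), 1,4-dioxane, 40 °C, argon
Reagents that add atoms: none
Why: Carbonate removes the N–H proton of 10 and sulfinate loss (Bamford–Stevens) releases aryldiazomethane 11 slowly; the divalent cobalt metalloradical takes it up with loss of N2 to give a cobalt-bound benzylic carbene radical at the future C3, which abstracts one hydrogen of the OCH2 group by 1,5-hydrogen-atom transfer through a six-membered transition state, and the α-aryloxy allyl radical formed at the future C2 attacks C3 with homolytic release of cobalt. The closest known reaction type is the metalloporphyrin-catalysed intramolecular carbene C–H insertion of ortho-alkoxyaryl sulfonylhydrazones to 2,3-dihydrobenzofurans, together with its enantioselective cobalt amidoporphyrin form, the radical 1,5-C–H alkylation with aryldiazomethanes made in situ, which accepts allylic C–H bonds and gives 2-substituted benzo-fused five-membered heterocycles. Ring B is closed by a 5-exo-tet radical substitution that forms C3–C2 and leaves C3 as a plain CH2, so nothing has to be removed afterwards. C2 is the only new stereocentre and is set by the catalyst: the chiral pocket of the D2-symmetric ligand chooses between the two enantiotopic hydrogens and holds the short-lived radical so that the bond forms on the same face. Site selectivity is secured by the substrate, since the OCH2 hydrogens are the only ones 1,5 to C3 (the other ortho substituent is a pivalate whose nearest C–H lies two atoms further out) and they are the weakest in the molecule, being both α to oxygen and allylic. Chemoselectivity over cyclopropanation, over closure at the CH2 end of the allyl radical (seven-membered ring) and over azine formation or uncatalysed dipolar cycloaddition rests on the radical character of the carbene, on the kinetic preference for the five-membered ring and on the low stationary concentration of 11.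

**Step 7**
Reactants: 12 (2R)-5-acetyl-2-(6-methylhepta-1,5-dien-2-yl)-2,3-dihydro-1-benzofuran-4,6-diyl bis(2,2-dimethylpropanoate)
Product: 13 1-[(2R)-4,6-dihydroxy-2-(6-methylhepta-1,5-dien-2-yl)-2,3-dihydro-1-benzofuran-5-yl]ethan-1-one
Conditions: NaOMe (2.5 equiv), MeOH, 0 °C to rt; then 1 M HCl to pH 5
Reagents that add atoms: none
Why: Methoxide transesterification cleaves the two aryl esters, which are activated by the ortho acetyl group; C2 has no acidic hydrogen and the alkenes are inert to base, so the stereocentre is retained.

**Step 8**
Reactants: 14 methyl 3-oxopentanoate; 15 N-methoxy-N-methylpropanamide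
Product: 17 methyl 4-methyl-3,5-dioxoheptanoate, via dilithium dienediolate 16 (not isolated)
Conditions: LDA (commercial solution, 2.2 equiv), THF, −78 to 0 °C; then 15, −78 to 0 °C; 1 M HCl
Reagents that add atoms: none
Why: γ-Acylation of a β-keto ester dianion at its more reactive terminal carbanion; the chelated tetrahedral adduct of the N-methoxy-N-methylamide prevents over-addition, and the labile C4 centre of 17 disappears in the next step.

**Step 9**
Reactants: 17 methyl 4-methyl-3,5-dioxoheptanoate
Product: 18 6-ethyl-4-hydroxy-5-methyl-2H-pyran-2-one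
Conditions: DBU (1.0 equiv), toluene, reflux; then 1 M HCl
Reagents that add atoms: none
Why: Base-mediated enol lactonisation (6-exo-trig attack of the C5 enolate oxygen on the ester) closes ring C with loss of methanol, driven by the conjugated 4-hydroxypyranone.

**Step 10**
Reactants: 13 1-[(2R)-4,6-dihydroxy-2-(6-methylhepta-1,5-dien-2-yl)-2,3-dihydro-1-benzofuran-5-yl]ethan-1-one
Product: 19 1-[(2R)-7-[(dimethylamino)methyl]-4,6-dihydroxy-2-(6-methylhepta-1,5-dien-2-yl)-2,3-dihydro-1-benzofuran-5-yl]ethan-1-one
Conditions: [Me2N=CH2]I (1.1 equiv), CH2Cl2, rt; then aq NaHCO3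
Reagents that add atoms: N,N-dimethylmethyleneiminium iodide, C[N+](C)=C.[I-]
Why: Phenolic Mannich aminomethylation with a preformed iminium salt; C7 is the only free position of ring A and lies ortho to the C6 hydroxyl, so a single regioisomer should form under neutral conditions that do not touch C2.

**Step 11**
Reactants: 19 1-[(2R)-7-[(dimethylamino)methyl]-4,6-dihydroxy-2-(6-methylhepta-1,5-dien-2-yl)-2,3-dihydro-1-benzofuran-5-yl]ethan-1-one; 18 6-ethyl-4-hydroxy-5-methyl-2H-pyran-2-one
Product: 21 3-{[(2R)-5-acetyl-4,6-dihydroxy-2-(6-methylhepta-1,5-dien-2-yl)-2,3-dihydro-1-benzofuran-7-yl]methyl}-6-ethyl-4-hydroxy-5-methyl-2H-pyran-2-one, via ortho-quinone methide 20 (not isolated)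
Conditions: 18 (1.5 equiv), 1,4-dioxane, 90 °C
Reagents that add atoms: none
Why: The acidic pyranone protonates the amine, loss of dimethylamine gives the ortho-quinone methide, and Michael addition of the nucleophilic C3 of the 4-hydroxypyranone restores the aromaticity of ring A; every other position of ring A is blocked, so only the heterodimer can form, and C2 is not involved.

**Compound list**
1 | 2-methylprop-2-en-1-ol | C=C(C)CO | starting material
2 | 1-bromo-3-methylbut-2-ene | CC(C)=CCBr | starting material
3 | dilithiated methallyl alcohol | [Li]CC(=C)CO[Li] | intermediate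
4 | 6-methyl-2-methylidenehept-5-en-1-ol | C=C(CO)CCC=C(C)C | intermediate
5 | 1-(2,4,6-trihydroxyphenyl)ethan-1-one | CC(=O)c1c(O)cc(O)cc1O | starting material
6 | 1-{2,6-dihydroxy-4-[(6-methyl-2-methylidenehept-5-en-1-yl)oxy]phenyl}ethan-1-one | CC(=O)c1c(O)cc(OCC(=C)CCC=C(C)C)cc1O | intermediate
7 | aryl iminium chloride (N,N-dimethyliminium salt of 8) | C[N+](C)=Cc1c(O)c(C(C)=O)c(O)cc1OCC(=C)CCC=C(C)C.[Cl-] | intermediate
8 | 3-acetyl-2,4-dihydroxy-6-[(6-methyl-2-methylidenehept-5-en-1-yl)oxy]benzaldehyde | O=Cc1c(O)c(C(C)=O)c(O)cc1OCC(=C)CCC=C(C)C | intermediate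
9 | 2-acetyl-4-formyl-5-[(6-methyl-2-methylidenehept-5-en-1-yl)oxy]benzene-1,3-diyl bis(2,2-dimethylpropanoate) | O=Cc1c(OC(=O)C(C)(C)C)c(C(C)=O)c(OC(=O)C(C)(C)C)cc1OCC(=C)CCC=C(C)C | intermediate
10 | (E)-2,4,6-triisopropylbenzenesulfonylhydrazone of 9 | CC(C)c1cc(C(C)C)c(S(=O)(=O)N/N=C/c2c(OC(=O)C(C)(C)C)c(C(C)=O)c(OC(=O)C(C)(C)C)cc2OCC(=C)CCC=C(C)C)c(C(C)C)c1 | intermediate
11 | 2-acetyl-4-(diazomethyl)-5-[(6-methyl-2-methylidenehept-5-en-1-yl)oxy]benzene-1,3-diyl bis(2,2-dimethylpropanoate) | [N-]=[N+]=Cc1c(OC(=O)C(C)(C)C)c(C(C)=O)c(OC(=O)C(C)(C)C)cc1OCC(=C)CCC=C(C)C | intermediate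
12 | (2R)-5-acetyl-2-(6-methylhepta-1,5-dien-2-yl)-2,3-dihydro-1-benzofuran-4,6-diyl bis(2,2-dimethylpropanoate) | C=C(CCC=C(C)C)[C@H]1Cc2c(OC(=O)C(C)(C)C)c(C(C)=O)c(OC(=O)C(C)(C)C)cc2O1 | intermediate
13 | 1-[(2R)-4,6-dihydroxy-2-(6-methylhepta-1,5-dien-2-yl)-2,3-dihydro-1-benzofuran-5-yl]ethan-1-one | C=C(CCC=C(C)C)[C@H]1Cc2c(O)c(C(C)=O)c(O)cc2O1 | intermediate
14 | methyl 3-oxopentanoate | CCC(=O)CC(=O)OC | starting material
15 | N-methoxy-N-methylpropanamide | CCC(=O)N(C)OC | starting material
16 | dilithium dienediolate of 14 | CC=C(O[Li])C=C(O[Li])OC | intermediate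
17 | methyl 4-methyl-3,5-dioxoheptanoate (C4 configurationally labile) | CCC(=O)C(C)C(=O)CC(=O)OC | intermediate
18 | 6-ethyl-4-hydroxy-5-methyl-2H-pyran-2-one | CCc1oc(=O)cc(O)c1C | intermediate
19 | 1-[(2R)-7-[(dimethylamino)methyl]-4,6-dihydroxy-2-(6-methylhepta-1,5-dien-2-yl)-2,3-dihydro-1-benzofuran-5-yl]ethan-1-one | C=C(CCC=C(C)C)[C@H]1Cc2c(O)c(C(C)=O)c(O)c(CN(C)C)c2O1 | intermediate
20 | (2R)-5-acetyl-4-hydroxy-7-methylidene-2-(6-methylhepta-1,5-dien-2-yl)-2,3-dihydro-1-benzofuran-6(7H)-one (ortho-quinone methide) | C=C(CCC=C(C)C)[C@H]1CC2=C(O1)C(=C)C(=O)C(C(C)=O)=C2O | intermediate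
21 | 3-{[(2R)-5-acetyl-4,6-dihydroxy-2-(6-methylhepta-1,5-dien-2-yl)-2,3-dihydro-1-benzofuran-7-yl]methyl}-6-ethyl-4-hydroxy-5-methyl-2H-pyran-2-one | C=C(CCC=C(C)C)[C@H]1Cc2c(O)c(C(C)=O)c(O)c(Cc3c(O)c(C)c(CC)oc3=O)c2O1 | target

**Step count**
- Total step count: 11.
- Longest linear sequence: 9 (steps 1–7, 10 and 11).

**Steps most likely to fail**

**Step 6.** Three things may go wrong.
- The diazo group may be lost before the catalyst reaches it, by uncatalysed intramolecular dipolar cycloaddition onto the neighbouring 1,1-disubstituted alkene or by azine formation. This is plausible because the carbene carbon is flanked by two ortho substituents and may enter the ligand pocket slowly.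
- Cyclopropanation may compete.
- Discrimination between the two enantiotopic hydrogens may be poor.

The fallback gives up diazo chemistry. It sets out from 5 and comes back at 13, so that steps 1 to 7 are bypassed. Mono-iodination of 5 (N-iodosuccinimide, MeCN, 0 °C) should give 1-(2,4,6-trihydroxy-3-iodophenyl)ethan-1-one F1. F1 and commercial myrcene then enter the enantioselective Heck/Tsuji–Trost heteroannulation of ortho-halophenols with 1,3-dienes (Pd2(dba)3, chiral sulfinamide–phosphine ligand, Na2CO3, 1,4-dioxane, 80 °C). The sequence is oxidative addition to zerovalent palladium, arylpalladation of the vinyl CH2 terminus of myrcene, and attack of the non-chelated hydroxyl para to the acetyl group on the internal end of the π-allyl palladium unit. This should give 13 directly. The route is kept as a fallback only, because it depends on telling apart two ortho hydroxyls and on a polyphenolic aryl iodide.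

**Step 2.** Alkylation may run on to the chelated hydroxyls, or activation of the 2-substituted allylic alcohol may be sluggish. The fallback lets acidity instead of the phosphonium betaine choose the site. It sets out from 4 and comes back at 6. Appel bromination of 4 (CBr4, PPh3, CH2Cl2, 0 °C) should give 2-(bromomethyl)-6-methylhepta-1,5-diene F2. F2 is used in a Williamson etherification of 5 with exactly one equivalent of K2CO3 in acetone at rt. Under these conditions only the non-chelated 4-OH is ionised and alkylated.

**Step 11.** Loss of the amine may be slow, liberated dimethylamine may add back to the quinone methide, or the pyranone may attack through oxygen instead of carbon. The fallback reverses the roles of the partners. It sets out from 18 and 13 and comes back at 21, so that step 10 is bypassed. Aminomethylation of 18 ([Me2N=CH2]I, CH2Cl2, rt; aq NaHCO3) should give 3-[(dimethylamino)methyl]-6-ethyl-4-hydroxy-5-methyl-2H-pyran-2-one F3. On warming with 13 in 1,4-dioxane, F3 releases the more electrophilic 3-methylidenepyran-2,4-dione, which is trapped by C7 of 13, the only free and strongly nucleophilic carbon of ring A.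

**Further compounds**
F1 | step 6 | 1-(2,4,6-trihydroxy-3-iodophenyl)ethan-1-one | CC(=O)c1c(O)cc(O)c(I)c1O
F2 | step 2 | 2-(bromomethyl)-6-methylhepta-1,5-diene | C=C(CBr)CCC=C(C)C
F3 | step 11 | 3-[(dimethylamino)methyl]-6-ethyl-4-hydroxy-5-methyl-2H-pyran-2-one | CCc1oc(=O)c(CN(C)C)c(O)c1C
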